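**Retrosynthetic overview**

1. Target ⇐ hydride reduction/acetal hydrolysis of an α-alkylidene γ-lactone ⇐ Horner–Wadsworth–Emmons union (C15=C16) of an α-phosphono lactone with a C11 trienal.
2. cis-Fused lactone (C14–C15 bond, C14 stereocenter) ⇐ Rh-carbenoid C–H insertion from the C26 oxygen; C26 carbinol ⇐ C10-OH-directed ketone reduction; enal ⇐ isopropenyl group (allylic oxidation, isomerisation).
3. C6–C5 bond and C6 stereocenter ⇐ visible-light deoxygenative Giese addition of the C6 radical (from the C6 alcohol) to tert-butyl acrylate.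
4. Spiro centre C11 and C10 carbinol ⇐ hydroxyl-directed epoxidation/semipinacol ring expansion of an alkenyl cyclobutanol ⇐ electrochemical Cr/Ni-catalysed alkenylation of cyclobutanone with an enol triflate (C11–C26 bond).
5. Ring order: ring A (cyclohexane) is bought in (S)-carvone, whose stereocenter relays to all others and is finally erased; ring B (cyclopentane) comes from the cyclobutanol by ring expansion; the lactone ring is temporary.

Assumption: atom labels are the customary iridal ones (ring A = C6–C11, C6 carries C5–C3, C7 carries C2/C1/C25, C10 carries CH3 and OH, C11 is the spiro atom; ring B = C11–C12–C13–C14–C26; side chain C15–C24, C27 = CH2OH), and all numbered starting materials are taken as purchasable.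

**Route**

Step 1
Reactants: 1 (S)-(+)-carvone [(5S)-2-methyl-5-(prop-1-en-2-yl)cyclohex-2-en-1-one]
Product: 4 (5R,6R)-2-methyl-5-(prop-1-en-2-yl)-6-(triethylsilyloxy)cyclohex-2-en-1-one, via lithium dienolate 2 (not isolated), via lithium alkoxide 3 (not isolated)
Conditions: LiN(i-Pr)2, THF, −78 °C; racemic 2-(phenylsulfonyl)-3-phenyloxaziridine, −78 °C; Et3SiCl, DMAP, −78 to 0 °C
Reagents that add atoms: 2-(phenylsulfonyl)-3-phenyloxaziridine, O=S(=O)(N1OC1c1ccccc1)c1ccccc1; chlorotriethylsilane, CC[Si](Cl)(CC)CC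
Why: Kinetic α′-deprotonation gives the cross-conjugated dienolate, which is hydroxylated (Davis enolate oxidation) on the face opposite the neighbouring isopropenyl group, so the bought stereocenter sets the new carbinol centre trans, and the alkoxide is silylated in the same flask.

Step 2
Reactants: 4 (5R,6R)-2-methyl-5-(prop-1-en-2-yl)-6-(triethylsilyloxy)cyclohex-2-en-1-one
Product: 6 (5R,6R)-2-methyl-5-(prop-1-en-2-yl)-6-(triethylsilyloxy)cyclohex-1-en-1-yl trifluoromethanesulfonate, via lithium enolate 5 (not isolated)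
Conditions: LiBH(s-Bu)3, THF, −78 °C; PhNTf2, −78 to 23 °C
Reagents that add atoms: N-phenylbis(trifluoromethanesulfonimide), O=S(=O)(N(c1ccccc1)S(=O)(=O)C(F)(F)F)C(F)(F)F
Why: Conjugate hydride reduction of the enone gives the enolate regiospecifically on the methyl-bearing side and O-triflation (enolate trapping) fixes it as the tetrasubstituted enol triflate; no stereocenter is formed or touched.

Step 3
Reactants: 6 the enol triflate; 7 cyclobutanone
Product: 9 (1R,6R)-2-(1-hydroxycyclobutyl)-3-methyl-6-(prop-1-en-2-yl)cyclohex-2-en-1-ol, via bis-silyl ether 8 (not isolated)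
Conditions: CrCl3 (20 mol %), NiCl2(dme) (5 mol %), 2,9-dimethyl-1,10-phenanthroline, Me3SiCl, Bu4NBF4, DMF, Al anode/Ni-foam cathode, undivided cell, constant current, 23 °C; then Bu4NF, THF
Reagents that add atoms: none
Why: Proposed new method: cathodically formed zerovalent nickel inserts into the C–OTf bond, the alkenyl group passes to trivalent chromium, and the alkenylchromium adds to cyclobutanone, whose strained carbonyl is aldehyde-like in electrophilicity, while Me3SiCl strips the chromium alkoxide so the cathode can return chromium to the divalent state; the closest known chemistry is the electrochemical chromium-catalytic Nozaki–Hiyama–Kishi coupling of alkenyl (pseudo)halides with aldehydes, extended here to a ketone acceptor and a fully substituted alkenyl partner, and it forms the C11–C26 bond of the future spirocycle without creating a stereocenter (fluoride then frees both hydroxyls).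

Step 4
Reactants: 9 the alkenyl cyclobutanol diol
Product: 11 (5R,6S,9R,10R)-6,10-dihydroxy-6-methyl-9-(prop-1-en-2-yl)spiro[4.5]decan-1-one, via epoxy diol 10 (not isolated)
Conditions: VO(acac)2 (5 mol %), t-BuOOH, CH2Cl2, 0 °C; then BF3·OEt2, −78 °C
Reagents that add atoms: tert-butyl hydroperoxide, CC(C)(C)OO
Why: Vanadium-catalysed hydroxyl-directed epoxidation puts the oxirane oxygen on the face of the free ring allylic hydroxyl (trans to isopropenyl), and the Lewis-acid semipinacol ring expansion of the cyclobutanol then moves a ring CH2 to C11 anti to the breaking C–O bond, so the C10 carbinol and the spiro centre C11 are set together and stereospecifically, with C10–OH cis to the new ketone carbon C26.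

Step 5
Reactants: 11 the spiro dihydroxy ketone; 12 tert-butyl acrylate
Product: 14 tert-butyl 3-[(5R,6S,9S,10R)-6-hydroxy-6-methyl-1-oxo-9-(prop-1-en-2-yl)spiro[4.5]decan-10-yl]propanoate, via benzoxazoline adduct 13 (not isolated)
Conditions: 3-phenylbenzoxazolium BF4, pyridine, MTBE, 23 °C; then 12 (5 equiv), Ir(ppy)2(dtbbpy)PF6 (1 mol %), DMSO/MTBE, 450 nm LEDs, 0 °C
Reagents that add atoms: none
Why: Photoredox deoxygenative Giese reaction: the benzoxazolium salt condenses with the secondary alcohol only, oxidation by the excited iridium complex and β-scission give the C6 radical, and the acrylate adds from the face opposite the neighbouring isopropenyl group and the axial C10 methyl, which forms the C6–C5 bond and places the chain cis to C10–OH and C26 (final C6 configuration).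

Step 6
Reactants: 14 the keto ester
Product: 15 tert-butyl 3-[(1R,5S,6S,9S,10R)-1,6-dihydroxy-6-methyl-9-(prop-1-en-2-yl)spiro[4.5]decan-10-yl]propanoate
Conditions: Me4NBH(OAc)3, MeCN/AcOH, −30 °C
Reagents that add atoms: none
Why: Hydroxyl-directed (Evans–Saksena) reduction: the borohydride bound to the C10 oxygen delivers hydride intramolecularly to the C10-facing side of the β-hydroxy ketone, giving the anti 1,3-diol and so the required C26 carbinol configuration.

Step 7
Reactants: 15 the diol ester; 16 (diethoxyphosphoryl)acetic acid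
Product: 18 diazo(diethoxyphosphoryl)acetate of the C26 alcohol of 15, via phosphonoacetate 17 (not isolated)
Conditions: DCC, DMAP (cat.), CH2Cl2, 0 °C; then 4-acetamidobenzenesulfonyl azide, DBU, MeCN, 0 °C
Reagents that add atoms: 4-acetamidobenzenesulfonyl azide, CC(=O)Nc1ccc(cc1)S(=O)(=O)N=[N+]=[N-]
Why: Steglich esterification acylates only the secondary C26 alcohol (the C10 alcohol is tertiary) and Regitz diazo transfer to the activated methylene installs the carbene precursor; no stereocenter changes.

Step 8
Reactants: 18 the diazo phosphonoacetate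
Product: 19 cis-fused α-(diethoxyphosphoryl) γ-lactone (O on C26 and C15 on C14 on the same face; C15 epimers)
Conditions: Rh2(OAc)4 (2 mol %), CH2Cl2, 40 °C, slow addition
Reagents that add atoms: none
Why: Rh-carbenoid intramolecular 1,5 C–H insertion can only reach the C14–H on the same face as the C26 oxygen (C11 bears no hydrogen), so the C14–C15 bond and the C14 stereocenter are formed cis-fused under control of C26; the C15 mixture is erased in step 14.

Step 9
Reactants: 19 the phosphono lactone
Product: 20 the 2-substituted acrolein (C7–C(=CH2)–CHO) derived from 19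
Conditions: SeO2, 1,4-dioxane, 80 °C
Reagents that add atoms: selenium dioxide, O=[Se]=O
Why: Selenium dioxide allylic oxidation (ene reaction then [2,3]-shift) oxidises the only allylic methyl group, that of the isopropenyl unit, to the aldehyde; C7 stays sp3 and untouched.

Step 10
Reactants: 20 the 2-substituted acrolein
Product: 22 dimethyl acetal of the (2Z) tetrasubstituted enal (C7=C2(CH3)–CH(OCH3)2), via enal 21 (not isolated)
Conditions: RhCl3·3H2O (5 mol %), MeOH, 60 °C; then HC(OMe)3, PPTS, 23 °C
Reagents that add atoms: trimethyl orthoformate, COC(OC)OC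
Why: Rhodium hydride addition/β-hydride elimination (alkene isomerisation) moves the double bond into the tetrasubstituted conjugated position, erasing the relay stereocenter C7 and favouring the Z enal (the small formyl group sits next to the substituted C6, minimising allylic strain); acetalisation then masks the aldehyde.

Step 11
Reactants: 23 1-propynylmagnesium bromide; 24 prenyl bromide (1-bromo-3-methylbut-2-ene)
Product: 25 7-methyloct-6-en-2-yne
Conditions: CuBr·SMe2 (5 mol %), THF, 0 to 23 °C
Reagents that add atoms: none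
Why: Copper-catalysed SN2 coupling of the alkynyl Grignard reagent at the primary carbon of the allylic bromide gives the skipped enyne.

Step 12
Reactants: 25 7-methyloct-6-en-2-yne
Product: 27 (2E)-2-iodo-7-methylocta-2,6-diene, via alkenylzirconocene 26 (not isolated)
Conditions: Cp2Zr(H)Cl (1.3 equiv), THF, 23 to 40 °C; I2, 0 °C
Reagents that add atoms: iodine, II
Why: Hydrozirconation is a syn addition that, after equilibration, places zirconium on the less hindered methyl-bearing alkyne carbon, and iodinolysis with retention gives the E alkenyl iodide (the C19=C20 geometry).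

Step 13
Reactants: 27 the alkenyl iodide; 28 acrolein
Product: 29 (2E,4E)-4,8-dimethylnona-2,4,7-trienal
Conditions: Pd(OAc)2 (5 mol %), Bu4NCl, NaHCO3, DMF, 40 °C
Reagents that add atoms: none
Why: Heck coupling under Jeffery conditions joins the alkenyl iodide to the acrolein terminus with retention of the trisubstituted alkene and formation of the E disubstituted alkene (C17=C18).

Step 14
Reactants: 22 the acetal phosphono lactone; 29 the trienal
Product: 30 (E)-α-alkylidene γ-lactone carrying the full tetraene side chain, the acetal and the tert-butyl ester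
Conditions: LiCl, DBU, MeCN, 0 to 23 °C
Reagents that add atoms: none
Why: Horner–Wadsworth–Emmons olefination under Masamune–Roush conditions gives the E alkylidene lactone (alkenyl chain anti to the lactone carbonyl), which is the C15=C16 geometry of the target; the mild base leaves the tert-butyl ester and acetal alone and removes the C15 stereocenter.

Step 15
Reactants: 30 the alkylidene lactone
Product: 32 CNP0261841.1 [(2Z)-2-[(1R,2S,5S,6R,10S)-1,10-dihydroxy-6-(3-hydroxypropyl)-2-[(2E,4E,6E)-1-hydroxy-6,10-dimethylundeca-2,4,6,9-tetraen-2-yl]-10-methylspiro[4.5]decan-7-ylidene]propanal], via triol acetal 31 (not isolated)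
Conditions: i-Bu2AlH (excess), CH2Cl2, −78 to 0 °C; then aq. oxalic acid, THF, 0 °C
Reagents that add atoms: water, O
Why: Hydride reduction opens the lactone 1,2-selectively to the C26/C27 diol and reduces the tert-butyl ester to the C3 alcohol, and mild acid hydrolysis of the allylic acetal unveils the enal; no stereocenter or alkene geometry is affected.

**Compound list**

1 | (S)-(+)-carvone, (5S)-2-methyl-5-(prop-1-en-2-yl)cyclohex-2-en-1-one | CC1=CC[C@@H](CC1=O)C(C)=C | starting material
2 | lithium cross-conjugated dienolate of 1 (deprotonated at the ring CH2 next to C=O) | CC1=CC[C@H](C(C)=C)C=C1[O-].[Li+] | intermediate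
3 | lithium alkoxide of (5R,6R)-6-hydroxycarvone (O trans to isopropenyl) | CC1=CC[C@H](C(C)=C)[C@@H]([O-])C1=O.[Li+] | intermediate
4 | (5R,6R)-2-methyl-5-(prop-1-en-2-yl)-6-(triethylsilyloxy)cyclohex-2-en-1-one | CC1=CC[C@H](C(C)=C)[C@@H](O[Si](CC)(CC)CC)C1=O | intermediate
5 | lithium (5R,6R)-2-methyl-5-(prop-1-en-2-yl)-6-(triethylsilyloxy)cyclohex-1-en-1-olate | CC1=C([O-])[C@H](O[Si](CC)(CC)CC)[C@@H](C(C)=C)CC1.[Li+] | intermediate
6 | (5R,6R)-2-methyl-5-(prop-1-en-2-yl)-6-(triethylsilyloxy)cyclohex-1-en-1-yl trifluoromethanesulfonate | CC1=C(OS(=O)(=O)C(F)(F)F)[C@H](O[Si](CC)(CC)CC)[C@@H](C(C)=C)CC1 | intermediate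
7 | cyclobutanone | O=C1CCC1 | starting material
8 | bis-silyl ether of 9 (ring O-SiEt3, cyclobutyl O-SiMe3) | CC1=C(C2(O[Si](C)(C)C)CCC2)[C@H](O[Si](CC)(CC)CC)[C@@H](C(C)=C)CC1 | intermediate
9 | (1R,6R)-2-(1-hydroxycyclobutyl)-3-methyl-6-(prop-1-en-2-yl)cyclohex-2-en-1-ol | CC1=C(C2(O)CCC2)[C@H](O)[C@@H](C(C)=C)CC1 | intermediate
10 | 2,3-epoxide of 9 (oxirane O cis to the ring OH, trans to isopropenyl) | C[C@]12CC[C@H](C(C)=C)[C@@H](O)[C@]1(O2)C1(O)CCC1 | intermediate
11 | (5R,6S,9R,10R)-6,10-dihydroxy-6-methyl-9-(prop-1-en-2-yl)spiro[4.5]decan-1-one | O=C1CCC[C@]12[C@H](O)[C@@H](C(C)=C)CC[C@]2(C)O | intermediate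
12 | tert-butyl acrylate | C=CC(=O)OC(C)(C)C | starting material
13 | 2-alkoxy-3-phenyl-2,3-dihydrobenzoxazole formed from the secondary (iridal C6) hydroxyl of 11 | O=C1CCC[C@]12[C@H](OC3Oc4ccccc4N3c3ccccc3)[C@@H](C(C)=C)CC[C@]2(C)O | intermediate
14 | tert-butyl 3-[(5R,6S,9S,10R)-6-hydroxy-6-methyl-1-oxo-9-(prop-1-en-2-yl)spiro[4.5]decan-10-yl]propanoate | O=C1CCC[C@]12[C@H](CCC(=O)OC(C)(C)C)[C@@H](C(C)=C)CC[C@]2(C)O | intermediate
15 | tert-butyl 3-[(1R,5S,6S,9S,10R)-1,6-dihydroxy-6-methyl-9-(prop-1-en-2-yl)spiro[4.5]decan-10-yl]propanoate | O[C@@H]1CCC[C@]12[C@H](CCC(=O)OC(C)(C)C)[C@@H](C(C)=C)CC[C@]2(C)O | intermediate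
16 | (diethoxyphosphoryl)acetic acid | CCOP(=O)(CC(=O)O)OCC | starting material
17 | (diethoxyphosphoryl)acetate of the C1 (iridal C26) hydroxyl of 15 | CCOP(=O)(OCC)CC(=O)O[C@@H]1CCC[C@]12[C@H](CCC(=O)OC(C)(C)C)[C@@H](C(C)=C)CC[C@]2(C)O | intermediate
18 | diazo(diethoxyphosphoryl)acetate of the C1 (iridal C26) hydroxyl of 15 | CCOP(=O)(OCC)C(=[N+]=[N-])C(=O)O[C@@H]1CCC[C@]12[C@H](CCC(=O)OC(C)(C)C)[C@@H](C(C)=C)CC[C@]2(C)O | intermediate
19 | cis-fused α-(diethoxyphosphoryl) γ-lactone across iridal C26(O)/C14(C15), isopropenyl at C7, tert-butyl propanoate chain at C6 (C15 epimers) | CCOP(=O)(OCC)C1C(=O)O[C@@H]2[C@H]1CC[C@]23[C@H](CCC(=O)OC(C)(C)C)[C@@H](C(C)=C)CC[C@]3(C)O | intermediate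
20 | as 19 with the C7 substituent oxidised to 1-formylvinyl, C(=CH2)CHO | CCOP(=O)(OCC)C1C(=O)O[C@@H]2[C@H]1CC[C@]23[C@H](CCC(=O)OC(C)(C)C)[C@@H](C(=C)C=O)CC[C@]3(C)O | intermediate
21 | as 19 with the (2Z) enal C7=C2(CH3)CHO (CHO cis to C6) | CCOP(=O)(OCC)C1C(=O)O[C@@H]2[C@H]1CC[C@]23[C@H](CCC(=O)OC(C)(C)C)/C(=C(/C)C=O)CC[C@]3(C)O | intermediate
22 | dimethyl acetal of 21 | CCOP(=O)(OCC)C1C(=O)O[C@@H]2[C@H]1CC[C@]23[C@H](CCC(=O)OC(C)(C)C)/C(=C(/C)C(OC)OC)CC[C@]3(C)O | intermediate
23 | 1-propynylmagnesium bromide | CC#C[Mg]Br | starting material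
24 | prenyl bromide, 1-bromo-3-methylbut-2-ene | CC(C)=CCBr | starting material
25 | 7-methyloct-6-en-2-yne | CC#CCC=C(C)C | intermediate
26 | chloro[(2E)-7-methylocta-2,6-dien-2-yl]zirconocene | C/C(=C\CC=C(C)C)[Zr](Cl)(C1C=CC=C1)C1C=CC=C1 | intermediate
27 | (2E)-2-iodo-7-methylocta-2,6-diene | C/C(I)=C\CC=C(C)C | intermediate
28 | acrolein | C=CC=O | starting material
29 | (2E,4E)-4,8-dimethylnona-2,4,7-trienal | O=C/C=C/C(C)=C/CC=C(C)C | intermediate
30 | (E)-α-[(2E,4E)-4,8-dimethylnona-2,4,7-trienylidene] γ-lactone of the spiro core, with C1 dimethyl acetal and C3 tert-butyl ester | CC(C)=CC/C=C(C)/C=C/C=C1/C(=O)O[C@@H]2[C@H]1CC[C@]23[C@H](CCC(=O)OC(C)(C)C)/C(=C(/C)C(OC)OC)CC[C@]3(C)O | intermediate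
31 | dimethyl acetal of the target aldehyde | CC(C)=CC/C=C(C)/C=C/C=C(/CO)[C@@H]1CC[C@]2([C@H](CCCO)/C(=C(/C)C(OC)OC)CC[C@]2(C)O)[C@@H]1O | intermediate
32 | CNP0261841.1, (2Z)-2-[(1R,2S,5S,6R,10S)-1,10-dihydroxy-6-(3-hydroxypropyl)-2-[(2E,4E,6E)-1-hydroxy-6,10-dimethylundeca-2,4,6,9-tetraen-2-yl]-10-methylspiro[4.5]decan-7-ylidene]propanal | CC(C)=CC/C=C(C)/C=C/C=C(/CO)[C@@H]1CC[C@]2([C@H](CCCO)/C(=C(/C)C=O)CC[C@]2(C)O)[C@@H]1O | target

**Step count and risks**

Total steps: 15. Longest linear sequence: 12 (steps 1–10, 14, 15); the trienal branch is 3 steps (11–13).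

Most likely to fail:

- Step 3 (the proposed electrochemical Cr/Ni alkenylation of a ketone). The hindered alkenylchromium may add too slowly to cyclobutanone, giving reduced alkene or homocoupling instead. Fallback with known chemistry, setting out from 6 and returning at 9: Pd(PPh3)4, Me3SnSnMe3 and LiCl convert 6 into the trimethylstannyl alkene F1; tin–lithium exchange with MeLi at −78 °C, then CeCl3 and cyclobutanone 7, gives the mono-silylated tertiary alcohol F2; Bu4NF then gives 9.

- Step 5 (photochemical Giese at C6). The C6 radical sits next to the carbon bearing the C26 ketone and can undergo a 1,2-acyl shift (ring expansion to a decalone) in competition with addition; activation of the hindered alcohol may also be slow.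

- Step 8 (Rh-carbenoid C–H insertion). O–H insertion into the free C10 alcohol, β-lactone formation or carbene dimerisation may compete. Fallback by enolate chemistry, setting out from 14 and returning at 19: LiN(SiMe3)2 (2.2 equiv) and ethyl bromoacetate alkylate C14 to give the keto diester F3 (C14 epimers, equilibrated with DBU); Me4NBH(OAc)3 followed by PPTS reduces the ketone from the C10 side and closes only the cis hydroxy ester to the lactone F4; LiN(i-Pr)2 and ClP(O)(OEt)2, then more LiN(i-Pr)2 (oxygen-to-carbon phosphorus shift), give 19. This is lower yielding because C14 is not controlled in the alkylation.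

Further compounds
F1 | step 3 | triethyl{[(1R,6R)-3-methyl-6-(prop-1-en-2-yl)-2-(trimethylstannyl)cyclohex-2-en-1-yl]oxy}silane | CC1=C([Sn](C)(C)C)[C@H](O[Si](CC)(CC)CC)[C@@H](C(C)=C)CC1
F2 | step 3 | 1-[(5R,6R)-2-methyl-5-(prop-1-en-2-yl)-6-(triethylsilyloxy)cyclohex-1-en-1-yl]cyclobutan-1-ol | CC1=C(C2(O)CCC2)[C@H](O[Si](CC)(CC)CC)[C@@H](C(C)=C)CC1
F3 | step 8 | C14-(2-ethoxy-2-oxoethyl) derivative of 14 (C14 epimers) | O=C1C(CC(=O)OCC)CC[C@]12[C@H](CCC(=O)OC(C)(C)C)[C@@H](C(C)=C)CC[C@]2(C)O
F4 | step 8 | cis-fused γ-lactone corresponding to 19 without the phosphoryl group | C1C(=O)O[C@@H]2[C@H]1CC[C@]23[C@H](CCC(=O)OC(C)(C)C)[C@@H](C(C)=C)CC[C@]3(C)O
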